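**Plan**
1. Cuts: the two E-alkenes of the side chains (Julia–Kocienski at the diene, Wittig at the enoic acid) and, in the core, two ring bonds: the bond joining the two sp2 ring carbons and the bond joining the two carbinol carbons of the cis-diol.
2. Enabling feature: the diol hydroxyl on the carbinol carbon remote from CH2OH lies 1,4 across the ring from the heptenyl-bearing sp2 carbon, and the neighbouring sp2 carbon carries CH2OH (an ester in disguise). The cyclohexene is therefore a 7-oxabicyclo[2.2.1]heptene-2-carboxylate whose oxygen bridge has been opened by β-elimination: four ring carbons and that oxygen are a furan, the other two ring carbons a propiolate.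
3. Forward: furan 3 + ethyl propiolate give the oxanorbornadiene (carbocycle and oxygen bridge in one event); hydroboration, oxidation and hydride reduction on the bicycle; alkoxide conjugate addition with opening of the bridge gives the cyclohexene with the tetrasubstituted alkene; then the enoate chain (Wittig) and the heptenyl chain (Julia–Kocienski).
4. Stereochemistry: the four ring stereocentres are set relative to the oxygen bridge by attack on the exo face of the bicycle (H at the cyanomethyl carbon, H at the silyloxy carbon, O at the ether carbon); the absolute configuration comes from a lipase resolution of bicyclic alcohol 9; both chain alkenes are set E by the olefinations.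

Key step: step 3

Assumption: in step 7 the lipase is taken to acetylate the enantiomer of 10 faster, as the empirical size rule for secondary alcohols predicts when the quaternary bridgehead side is the large substituent; the unreacted alcohol then has the required configuration.
Remark: compounds 5 to 9 are racemic; their names and SMILES show the enantiomer that is carried on. Locants are those of each compound's own name.

Step 1
Reactants: 1 4-bromo-2-furaldehyde
Product: 2 2-(4-bromofuran-2-yl)-1,3-dioxolane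
Conditions: ethylene glycol, TsOH·H2O (cat.), toluene, reflux, Dean–Stark trap
Reagents that add atoms: ethylene glycol OCCO
Why: Acid-catalysed acetalisation with azeotropic removal of water should mask the formyl group, which would otherwise make the furan too electron-poor to serve as a diene, and keeps this carbon at the aldehyde oxidation level for the late olefination.

Step 2
Reactants: 2 2-(4-bromofuran-2-yl)-1,3-dioxolane
Product: 3 2-[5-(1,3-dioxolan-2-yl)furan-3-yl]acetonitrile
Conditions: Me3SiCH2CN, Pd2(dba)3 (cat.), Xantphos, ZnF2 (0.6 equiv), DMF, 90 °C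
Reagents that add atoms: (trimethylsilyl)acetonitrile C[Si](C)(C)CC#N
Why: Palladium-catalysed cross-coupling of a heteroaryl bromide with a silylacetonitrile under fluoride activation (nitrile α-arylation) should place the cyanomethyl group on C-4 of the furan, the nitrile being a two-carbon aldehyde equivalent that is inert to cycloaddition, borane and alkoxide.

Step 3
Reactants: 3 2-[5-(1,3-dioxolan-2-yl)furan-3-yl]acetonitrile; 4 ethyl propiolate
Product: 5 rac-ethyl (1R,4R)-5-(cyanomethyl)-1-(1,3-dioxolan-2-yl)-7-oxabicyclo[2.2.1]hepta-2,5-diene-2-carboxylate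
Conditions: 4 (3 equiv), toluene, 90 °C, sealed tube; chromatography on Et3N-deactivated silica
Reagents that add atoms: none
Why: Thermal, concerted and suprafacial [4+2] cycloaddition (Diels–Alder reaction of a furan with an alkynoate, the reaction type that gives 7-oxanorbornadiene-2-carboxylates), in which furan 3 gives up its aromaticity and bonds C-2 to the α-carbon and C-5 to the β-carbon of 4. Both rings of the 7-oxabicyclo[2.2.1]heptadiene, the six-membered carbocycle and the oxygen-bridged five-membered ring, close in this one intermolecular event. The two bridgehead stereocentres C-1 and C-4 arise together and their relative configuration is fixed by the oxygen bridge; no absolute control is needed because 5 is carried on as a racemate and resolved at step 7. The step needs regioselectivity, which should come from the larger HOMO coefficient at the unsubstituted C-5 of the furan (next to the 4-alkyl group): it pairs with the electrophilic β-carbon of the propiolate and so puts the ester carbon on the acetal-bearing bridgehead. It also needs a diene that is not deactivated, which the acetal oxidation level at the former formyl carbon secures. The ester next to the bridgehead oxygen is what later allows the bridge to be opened and the double bond moved to its place in the target.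

Step 4
Reactants: 5 oxanorbornadiene ester
Product: 7 rac-ethyl (1S,4R,5R,6R)-5-(cyanomethyl)-1-(1,3-dioxolan-2-yl)-6-hydroxy-7-oxabicyclo[2.2.1]hept-2-ene-2-carboxylate, via exo-organoborane 6 (not isolated)
Conditions: 9-BBN, THF, 0 °C to rt; then 30% H2O2, aq. NaOAc, 0 °C
Reagents that add atoms: 9-borabicyclo[3.3.1]nonane [H]B1C2CCCC1CCC2 (boron of 6 only); hydrogen peroxide OO
Why: Hydroboration–oxidation: the strained, more electron-rich trisubstituted alkene should react in preference to the enoate, boron goes to the unsubstituted carbon, and boron and hydrogen are both delivered to the exo face (the side of the oxygen bridge), which sets C-5 (cyanomethyl endo) and C-6 (hydroxyl exo), while buffered peroxide spares ester, nitrile and enoate.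

Step 5
Reactants: 7 exo-alcohol
Product: 8 rac-ethyl (1R,4R,5S)-5-(cyanomethyl)-1-(1,3-dioxolan-2-yl)-6-oxo-7-oxabicyclo[2.2.1]hept-2-ene-2-carboxylate
Conditions: Dess–Martin periodinane, NaHCO3, CH2Cl2, 0 °C to rt
Reagents that add atoms: none
Why: Dess–Martin oxidation under buffered, non-basic conditions should give the ketone without epimerising the adjacent C-5 centre or opening the oxygen bridge by β-elimination.

Step 6
Reactants: 8 ketone
Product: 9 rac-ethyl (1S,4R,5R,6S)-5-(cyanomethyl)-1-(1,3-dioxolan-2-yl)-6-hydroxy-7-oxabicyclo[2.2.1]hept-2-ene-2-carboxylate (6-endo alcohol)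
Conditions: NaBH4, CeCl3·7H2O, MeOH, −78 °C
Reagents that add atoms: none
Why: Luche reduction: hydride should attack the carbonyl from the exo face, as is usual for 7-oxanorbornanones, so the hydroxyl ends up endo and cis to the cyanomethyl group, which is the relationship required in the target.

Step 7
Reactants: 9 racemic endo-alcohol
Product: 10 ethyl (1S,4R,5R,6S)-5-(cyanomethyl)-1-(1,3-dioxolan-2-yl)-6-hydroxy-7-oxabicyclo[2.2.1]hept-2-ene-2-carboxylate (single enantiomer)
Conditions: Amano lipase PS, vinyl acetate, MTBE, 30 °C, to about half conversion; chromatography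
Reagents that add atoms: none
Why: Lipase-catalysed kinetic resolution by irreversible transesterification with vinyl acetate should acetylate the enantiomer of 10 faster, so that unreacted 10, which carries the absolute configuration of all four ring stereocentres of the target, is separated from the acetate.

Step 8
Reactants: 10 resolved endo-alcohol
Product: 11 ethyl (1S,4R,5S,6S)-6-[(tert-butyldimethylsilyl)oxy]-5-(cyanomethyl)-1-(1,3-dioxolan-2-yl)-7-oxabicyclo[2.2.1]hept-2-ene-2-carboxylate
Conditions: TBSOTf, 2,6-lutidine, CH2Cl2, −78 °C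
Reagents that add atoms: tert-butyldimethylsilyl triflate CC(C)(C)[Si](C)(C)OS(=O)(=O)C(F)(F)F
Why: Silylation of the hindered secondary alcohol with the silyl triflate at low temperature protects it against alkoxide formation and lactonisation in the next step, and the dioxolane should survive at −78 °C with the hindered base.

Step 9
Reactants: 11 silyl ether
Product: 13 ethyl (3S,4S,5S,6R)-3-[(tert-butyldimethylsilyl)oxy]-4-(cyanomethyl)-2-(1,3-dioxolan-2-yl)-5-hydroxy-6-[(4-methoxybenzyl)oxy]cyclohex-1-ene-1-carboxylate, via sodium ester enolate 12 (not isolated)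
Conditions: 4-methoxybenzyl alcohol, NaH, THF, 0 °C; then 11, −40 to 0 °C; aq. NH4Cl at −20 °C
Reagents that add atoms: 4-methoxybenzyl alcohol COc1ccc(CO)cc1
Why: Oxa-Michael addition of the alkoxide to the strained enoate from the exo face gives enolate 12, which should cleave the β C–O bond of the oxygen bridge (E1cB ring-opening known for 7-oxanorbornane-2-carboxylate enolates), so that the new C-6 ether and the released C-5 hydroxyl are cis and the alkene moves into the tetrasubstituted position of the target.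

Step 10
Reactants: 13 4-methoxybenzyl ether
Product: 14 ethyl (3S,4S,5S,6R)-3-[(tert-butyldimethylsilyl)oxy]-4-(cyanomethyl)-2-(1,3-dioxolan-2-yl)-5,6-dihydroxycyclohex-1-ene-1-carboxylate
Conditions: DDQ, CH2Cl2/pH 7 buffer, 0 °C
Reagents that add atoms: none
Why: Oxidative cleavage of the 4-methoxybenzyl ether with DDQ in wet dichloromethane should release the second hydroxyl of the cis-diol without touching silyl ether, acetal, nitrile or enoate.

Step 11
Reactants: 14 diol ester
Product: 15 2-[(1S,2S,5R,6S)-2-[(tert-butyldimethylsilyl)oxy]-3-(1,3-dioxolan-2-yl)-5,6-dihydroxy-4-(hydroxymethyl)cyclohex-3-en-1-yl]acetaldehyde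
Conditions: i-Bu2AlH (excess), CH2Cl2, −78 °C; aq. Rochelle salt
Reagents that add atoms: water O
Why: Reduction with i-Bu2AlH at low temperature should take the conjugated ester to the allylic alcohol and stop the nitrile at the N-aluminated imine, which gives the aldehyde on aqueous work-up.

Step 12
Reactants: 15 triol aldehyde; 16 ethyl 2-(triphenyl-λ5-phosphanylidene)propanoate
Product: 17 ethyl (2E)-4-[(1S,2S,5R,6S)-2-[(tert-butyldimethylsilyl)oxy]-3-(1,3-dioxolan-2-yl)-5,6-dihydroxy-4-(hydroxymethyl)cyclohex-3-en-1-yl]-2-methylbut-2-enoate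
Conditions: CH2Cl2, rt
Reagents that add atoms: none
Why: Wittig reaction with a stabilised, α-branched ylide should form the trisubstituted enoate with E geometry and tolerates the free hydroxyl groups.

Step 13
Reactants: 17 triol enoate
Product: 18 ethyl (2E)-4-[(1R,2S,5R,6S)-2,5,6-tris[(tert-butyldimethylsilyl)oxy]-4-{[(tert-butyldimethylsilyl)oxy]methyl}-3-(1,3-dioxolan-2-yl)cyclohex-3-en-1-yl]-2-methylbut-2-enoate
Conditions: TBSOTf (excess), 2,6-lutidine, CH2Cl2, −78 to −20 °C
Reagents that add atoms: tert-butyldimethylsilyl triflate CC(C)(C)[Si](C)(C)OS(=O)(=O)C(F)(F)F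
Why: Exhaustive silylation with the silyl triflate and a hindered base protects the three hydroxyl groups for the base-mediated olefination.

Step 14
Reactants: 18 fully silylated acetal
Product: 19 ethyl (2E)-4-[(1R,2S,5R,6S)-2,5,6-tris[(tert-butyldimethylsilyl)oxy]-4-{[(tert-butyldimethylsilyl)oxy]methyl}-3-formylcyclohex-3-en-1-yl]-2-methylbut-2-enoate
Conditions: PPTS (cat.), acetone/H2O, 40 °C
Reagents that add atoms: water O
Why: Mild acid-catalysed acetal hydrolysis, fast here because the oxocarbenium ion is conjugated with the ring alkene, should release the enal while the silyl ethers remain.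

Step 15
Reactants: 20 1-phenyl-1H-tetrazole-5-thiol; 21 1-bromohexane
Product: 22 5-(hexylsulfanyl)-1-phenyl-1H-tetrazole
Conditions: K2CO3, acetone, reflux
Reagents that add atoms: none
Why: S-alkylation of the thiolate by SN2 displacement of the primary bromide.

Step 16
Reactants: 22 sulfide
Product: 23 5-(hexylsulfonyl)-1-phenyl-1H-tetrazole
Conditions: 30% H2O2, (NH4)6Mo7O24·4H2O (cat.), EtOH, rt
Reagents that add atoms: hydrogen peroxide OO
Why: Molybdate-catalysed oxidation of the sulfide with hydrogen peroxide gives the sulfone needed for the Julia–Kocienski reaction.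

Step 17
Reactants: 19 enal; 23 5-(hexylsulfonyl)-1-phenyl-1H-tetrazole
Product: 24 ethyl (2E)-4-[(1R,2S,5R,6S)-2,5,6-tris[(tert-butyldimethylsilyl)oxy]-4-{[(tert-butyldimethylsilyl)oxy]methyl}-3-[(1E)-hept-1-en-1-yl]cyclohex-3-en-1-yl]-2-methylbut-2-enoate
Conditions: 23, KN(SiMe3)2, DME, −60 °C; then 19, −60 °C to rt
Reagents that add atoms: none
Why: Julia–Kocienski olefination: addition of the metalated phenyltetrazolyl sulfone to the enal, Smiles rearrangement and loss of SO2 and tetrazolate should give the disubstituted alkene with E geometry (favoured with the potassium base in DME) and complete the diene.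

Step 18
Reactants: 24 silylated diene ester
Product: 25 ethyl (2E)-4-[(1R,2S,5R,6S)-3-[(1E)-hept-1-en-1-yl]-2,5,6-trihydroxy-4-(hydroxymethyl)cyclohex-3-en-1-yl]-2-methylbut-2-enoate
Conditions: Bu4NF (excess), THF, 0 °C to rt
Reagents that add atoms: none
Why: Fluoride-mediated desilylation removes all four silyl ethers under non-acidic conditions that the acid-sensitive allylic alcohols and the diene should tolerate.

Step 19
Reactants: 25 tetraol ethyl ester
Product: 26 pestallic acid P, (2E)-4-[(1R,2S,5R,6S)-3-[(1E)-hept-1-en-1-yl]-2,5,6-trihydroxy-4-(hydroxymethyl)cyclohex-3-en-1-yl]-2-methylbut-2-enoic acid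
Conditions: LiOH, THF/MeOH/H2O, rt; then dilute HCl to pH 4 at 0 °C
Reagents that add atoms: lithium hydroxide [Li+].[OH-]
Why: Saponification of the ethyl ester and careful acidification should give the acid without change of alkene geometry or of any stereocentre.

**Compound list**
1 | 4-bromo-2-furaldehyde | O=Cc1cc(Br)co1 | starting material
2 | 2-(4-bromofuran-2-yl)-1,3-dioxolane | Brc1coc(C2OCCO2)c1 | intermediate
3 | 2-[5-(1,3-dioxolan-2-yl)furan-3-yl]acetonitrile | N#CCc1coc(C2OCCO2)c1 | intermediate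
4 | ethyl propiolate | C#CC(=O)OCC | starting material
5 | rac-ethyl (1R,4R)-5-(cyanomethyl)-1-(1,3-dioxolan-2-yl)-7-oxabicyclo[2.2.1]hepta-2,5-diene-2-carboxylate | [C@]12(C3OCCO3)O[C@H](C=C1C(=O)OCC)C(CC#N)=C2 | intermediate
6 | exo-organoborane: 5 carrying a 9-borabicyclo[3.3.1]nonan-9-yl group at C-6 (exo) and hydrogen at C-5 (exo), racemic | [C@]12(C3OCCO3)O[C@H](C=C1C(=O)OCC)[C@H](CC#N)[C@H]2B1C2CCCC1CCC2 | intermediate
7 | rac-ethyl (1S,4R,5R,6R)-5-(cyanomethyl)-1-(1,3-dioxolan-2-yl)-6-hydroxy-7-oxabicyclo[2.2.1]hept-2-ene-2-carboxylate (5-endo, 6-exo) | [C@]12(C3OCCO3)O[C@H](C=C1C(=O)OCC)[C@H](CC#N)[C@H]2O | intermediate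
8 | rac-ethyl (1R,4R,5S)-5-(cyanomethyl)-1-(1,3-dioxolan-2-yl)-6-oxo-7-oxabicyclo[2.2.1]hept-2-ene-2-carboxylate (5-endo) | [C@]12(C3OCCO3)O[C@H](C=C1C(=O)OCC)[C@H](CC#N)C2=O | intermediate
9 | rac-ethyl (1S,4R,5R,6S)-5-(cyanomethyl)-1-(1,3-dioxolan-2-yl)-6-hydroxy-7-oxabicyclo[2.2.1]hept-2-ene-2-carboxylate (5-endo, 6-endo) | [C@]12(C3OCCO3)O[C@H](C=C1C(=O)OCC)[C@H](CC#N)[C@@H]2O | intermediate
10 | ethyl (1S,4R,5R,6S)-5-(cyanomethyl)-1-(1,3-dioxolan-2-yl)-6-hydroxy-7-oxabicyclo[2.2.1]hept-2-ene-2-carboxylate, single enantiomer | [C@]12(C3OCCO3)O[C@H](C=C1C(=O)OCC)[C@H](CC#N)[C@@H]2O | intermediate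
11 | ethyl (1S,4R,5S,6S)-6-[(tert-butyldimethylsilyl)oxy]-5-(cyanomethyl)-1-(1,3-dioxolan-2-yl)-7-oxabicyclo[2.2.1]hept-2-ene-2-carboxylate | [C@]12(C3OCCO3)O[C@H](C=C1C(=O)OCC)[C@H](CC#N)[C@@H]2O[Si](C)(C)C(C)(C)C | intermediate
12 | sodium ester enolate of the 3-exo-(4-methoxybenzyloxy) adduct of 11 | [C@]12(C3OCCO3)O[C@H]([C@H](OCc3ccc(OC)cc3)C1=C([O-])OCC)[C@H](CC#N)[C@@H]2O[Si](C)(C)C(C)(C)C.[Na+] | intermediate
13 | ethyl (3S,4S,5S,6R)-3-[(tert-butyldimethylsilyl)oxy]-4-(cyanomethyl)-2-(1,3-dioxolan-2-yl)-5-hydroxy-6-[(4-methoxybenzyl)oxy]cyclohex-1-ene-1-carboxylate | C1(C2OCCO2)=C(C(=O)OCC)[C@@H](OCc2ccc(OC)cc2)[C@@H](O)[C@H](CC#N)[C@@H]1O[Si](C)(C)C(C)(C)C | intermediate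
14 | ethyl (3S,4S,5S,6R)-3-[(tert-butyldimethylsilyl)oxy]-4-(cyanomethyl)-2-(1,3-dioxolan-2-yl)-5,6-dihydroxycyclohex-1-ene-1-carboxylate | C1(C2OCCO2)=C(C(=O)OCC)[C@@H](O)[C@@H](O)[C@H](CC#N)[C@@H]1O[Si](C)(C)C(C)(C)C | intermediate
15 | 2-[(1S,2S,5R,6S)-2-[(tert-butyldimethylsilyl)oxy]-3-(1,3-dioxolan-2-yl)-5,6-dihydroxy-4-(hydroxymethyl)cyclohex-3-en-1-yl]acetaldehyde | C1(C2OCCO2)=C(CO)[C@@H](O)[C@@H](O)[C@H](CC=O)[C@@H]1O[Si](C)(C)C(C)(C)C | intermediate
16 | ethyl 2-(triphenyl-λ5-phosphanylidene)propanoate | CCOC(=O)C(C)=P(c1ccccc1)(c1ccccc1)c1ccccc1 | starting material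
17 | ethyl (2E)-4-[(1S,2S,5R,6S)-2-[(tert-butyldimethylsilyl)oxy]-3-(1,3-dioxolan-2-yl)-5,6-dihydroxy-4-(hydroxymethyl)cyclohex-3-en-1-yl]-2-methylbut-2-enoate | C1(C2OCCO2)=C(CO)[C@@H](O)[C@@H](O)[C@H](C/C=C(\C)C(=O)OCC)[C@@H]1O[Si](C)(C)C(C)(C)C | intermediate
18 | ethyl (2E)-4-[(1R,2S,5R,6S)-2,5,6-tris[(tert-butyldimethylsilyl)oxy]-4-{[(tert-butyldimethylsilyl)oxy]methyl}-3-(1,3-dioxolan-2-yl)cyclohex-3-en-1-yl]-2-methylbut-2-enoate | C1(C2OCCO2)=C(CO[Si](C)(C)C(C)(C)C)[C@@H](O[Si](C)(C)C(C)(C)C)[C@@H](O[Si](C)(C)C(C)(C)C)[C@H](C/C=C(\C)C(=O)OCC)[C@@H]1O[Si](C)(C)C(C)(C)C | intermediate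
19 | ethyl (2E)-4-[(1R,2S,5R,6S)-2,5,6-tris[(tert-butyldimethylsilyl)oxy]-4-{[(tert-butyldimethylsilyl)oxy]methyl}-3-formylcyclohex-3-en-1-yl]-2-methylbut-2-enoate | O=CC1=C(CO[Si](C)(C)C(C)(C)C)[C@@H](O[Si](C)(C)C(C)(C)C)[C@@H](O[Si](C)(C)C(C)(C)C)[C@H](C/C=C(\C)C(=O)OCC)[C@@H]1O[Si](C)(C)C(C)(C)C | intermediate
20 | 1-phenyl-1H-tetrazole-5-thiol | SC1=NN=NN1c1ccccc1 | starting material
21 | 1-bromohexane | CCCCCCBr | starting material
22 | 5-(hexylsulfanyl)-1-phenyl-1H-tetrazole | CCCCCCSC1=NN=NN1c1ccccc1 | intermediate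
23 | 5-(hexylsulfonyl)-1-phenyl-1H-tetrazole | CCCCCCS(=O)(=O)C1=NN=NN1c1ccccc1 | intermediate
24 | ethyl (2E)-4-[(1R,2S,5R,6S)-2,5,6-tris[(tert-butyldimethylsilyl)oxy]-4-{[(tert-butyldimethylsilyl)oxy]methyl}-3-[(1E)-hept-1-en-1-yl]cyclohex-3-en-1-yl]-2-methylbut-2-enoate | CCCCC/C=C/C1=C(CO[Si](C)(C)C(C)(C)C)[C@@H](O[Si](C)(C)C(C)(C)C)[C@@H](O[Si](C)(C)C(C)(C)C)[C@H](C/C=C(\C)C(=O)OCC)[C@@H]1O[Si](C)(C)C(C)(C)C | intermediate
25 | ethyl (2E)-4-[(1R,2S,5R,6S)-3-[(1E)-hept-1-en-1-yl]-2,5,6-trihydroxy-4-(hydroxymethyl)cyclohex-3-en-1-yl]-2-methylbut-2-enoate | CCCCC/C=C/C1=C(CO)[C@@H](O)[C@@H](O)[C@H](C/C=C(\C)C(=O)OCC)[C@@H]1O | intermediate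
26 | pestallic acid P, (2E)-4-[(1R,2S,5R,6S)-3-[(1E)-hept-1-en-1-yl]-2,5,6-trihydroxy-4-(hydroxymethyl)cyclohex-3-en-1-yl]-2-methylbut-2-enoic acid | CCCCC/C=C/C1=C(CO)[C@@H](O)[C@@H](O)[C@H](C/C=C(\C)C(=O)O)[C@@H]1O | target

Total step count: 19. Longest linear sequence: 17 steps (steps 1 to 14 and 17 to 19, from 1); steps 15 and 16 make the sulfone in a side branch.

**Steps most likely to fail**

1. Step 3. The furan is only moderately electron-rich and the alkyne is singly activated, so the cycloaddition may be slow and be overtaken by polymerisation of the propiolate, by a second addition to the product, or by loss of regioselectivity. Fallback, from 3 and 4 back to 5: 4 is brominated at the alkyne terminus (N-bromosuccinimide, AgNO3 cat., acetone) to ethyl 3-bromopropiolate F1, a far more reactive and more polarised dienophile. Its cycloaddition with 3 (benzene, rt to 50 °C) should give rac-ethyl 3-bromo-5-(cyanomethyl)-1-(1,3-dioxolan-2-yl)-7-oxabicyclo[2.2.1]hepta-2,5-diene-2-carboxylate F2. Hydrodebromination of this β-bromo enoate (Bu3SnH, Pd(PPh3)4 cat., THF, rt) returns to 5.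

2. Step 7. The lipase may discriminate poorly between the enantiomers of a hindered endo alcohol, or in the opposite sense. Fallback, from racemic 9 back to 14, by resolution through covalent diastereomers: racemic 9 is silylated as in step 8 (racemic 11), and the ring-opening of step 9 is run with sodium (S)-1-(4-methoxyphenyl)ethoxide in place of the achiral alkoxide. This should give ethyl (3S,4S,5S,6R)-3-[(tert-butyldimethylsilyl)oxy]-4-(cyanomethyl)-2-(1,3-dioxolan-2-yl)-5-hydroxy-6-[(1S)-1-(4-methoxyphenyl)ethoxy]cyclohex-1-ene-1-carboxylate F3 together with its (3R,4R,5R,6S) diastereomer F4, which are separated by chromatography. Cleavage of the benzylic ether of F3 with DDQ, as in step 10, gives 14.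

3. Step 9. Ring-opening may lose out to retro-addition, ester exchange with the alkoxide, silyl migration to the released alkoxide, or deprotonation next to the nitrile. Fallback, from 11 back to 14, with the two events separated and boron as the oxygen carrier: copper-catalysed conjugate borylation of 11 (B2pin2, CuCl, Xantphos, NaOtBu, MeOH, THF, rt) from the exo face should give ethyl 6-endo-[(tert-butyldimethylsilyl)oxy]-5-endo-(cyanomethyl)-1-(1,3-dioxolan-2-yl)-3-exo-(4,4,5,5-tetramethyl-1,3,2-dioxaborolan-2-yl)-7-oxabicyclo[2.2.1]heptane-2-endo-carboxylate F5. Oxidation with retention (NaBO3·4H2O, THF/H2O) gives the 3-exo-hydroxy ester F6. Treatment with KN(SiMe3)2 (2.2 equiv, THF, −78 °C) forms the alkoxide ester enolate, which can only expel the oxygen bridge, and gives diol 14 directly; 13 and step 10 are bypassed.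

**Further compounds**
F1 | step 3 | ethyl 3-bromopropiolate | BrC#CC(=O)OCC
F2 | step 3 | rac-ethyl 3-bromo-5-(cyanomethyl)-1-(1,3-dioxolan-2-yl)-7-oxabicyclo[2.2.1]hepta-2,5-diene-2-carboxylate | [C@]12(C3OCCO3)O[C@H](C(Br)=C1C(=O)OCC)C(CC#N)=C2
F3 | step 7 | ethyl (3S,4S,5S,6R)-3-[(tert-butyldimethylsilyl)oxy]-4-(cyanomethyl)-2-(1,3-dioxolan-2-yl)-5-hydroxy-6-[(1S)-1-(4-methoxyphenyl)ethoxy]cyclohex-1-ene-1-carboxylate | C1(C2OCCO2)=C(C(=O)OCC)[C@@H](O[C@@H](C)c2ccc(OC)cc2)[C@@H](O)[C@H](CC#N)[C@@H]1O[Si](C)(C)C(C)(C)C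
F4 | step 7 | ethyl (3R,4R,5R,6S)-3-[(tert-butyldimethylsilyl)oxy]-4-(cyanomethyl)-2-(1,3-dioxolan-2-yl)-5-hydroxy-6-[(1S)-1-(4-methoxyphenyl)ethoxy]cyclohex-1-ene-1-carboxylate | C1(C2OCCO2)=C(C(=O)OCC)[C@H](O[C@@H](C)c2ccc(OC)cc2)[C@H](O)[C@@H](CC#N)[C@H]1O[Si](C)(C)C(C)(C)C
F5 | step 9 | ethyl 6-endo-[(tert-butyldimethylsilyl)oxy]-5-endo-(cyanomethyl)-1-(1,3-dioxolan-2-yl)-3-exo-(4,4,5,5-tetramethyl-1,3,2-dioxaborolan-2-yl)-7-oxabicyclo[2.2.1]heptane-2-endo-carboxylate | [C@]12(C3OCCO3)O[C@H]([C@H](B3OC(C)(C)C(C)(C)O3)[C@H]1C(=O)OCC)[C@H](CC#N)[C@@H]2O[Si](C)(C)C(C)(C)C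
F6 | step 9 | ethyl 6-endo-[(tert-butyldimethylsilyl)oxy]-5-endo-(cyanomethyl)-1-(1,3-dioxolan-2-yl)-3-exo-hydroxy-7-oxabicyclo[2.2.1]heptane-2-endo-carboxylate | [C@]12(C3OCCO3)O[C@H]([C@H](O)[C@H]1C(=O)OCC)[C@H](CC#N)[C@@H]2O[Si](C)(C)C(C)(C)C
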